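The data come from a simulation from invented constants; noise was put on by code.

If two nucleophiles compete for one short-lived intermediate and we take its level as steady, each portion of substrate consumed splits as S·b to d, where b and d are the equivalents of first and second nucleophile and S weights the first.

| flask | substrate | first nucleophile | second nucleophile | protic impurity | remark | time |
|---|---|---|---|---|---|---|
| north-west | 0.10 M | 0.80 equiv | 1.1 equiv | 0.050 M | run made earlier |  |
| east | 0.10 M | 0.80 equiv | 2.8 equiv | 0.050 M | run made earlier |  |
| north-east | 0.10 M | 0.80 equiv | 7.2 equiv | 0.050 M | run made earlier |  |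
| Sunday's | 0.10 M | 0.800 equiv | 1.20 equiv | 0.0500 M |  | 2.0 d |
| Friday's | 0.10 M | 0.800 equiv | 3.00 equiv | 0.0500 M |  | 2.0 d |
| Wednesday's | 0.10 M | 0.800 equiv | 7.50 equiv | 0.0500 M |  | 2.0 d |

- north-west (time / h: target / %, substrate / %): 10.0: 14.1, 73.1; 20.0: 21.5, 54.3; 30.0: 24.1, 41.5; 40.0: 24.3, 31.6; 50.0: 24.0, 24.9
- east (time / h: target / %, substrate / %): 4.00: 5.2, 87.6; 8.00: 8.3, 76.4; 15.0: 11.4, 61.5; 25.0: 16.2, 43.9; 50.0: 17.9, 20.0
- north-east (time / h: target / %, substrate / %): 4.00: 2.9, 86.5; 8.00: 4.6, 74.5; 15.0: 7.3, 57.7; 25.0: 8.6, 39.7; 50.0: 9.5, 16.9

(standard deviation of a reading: 0.5 percentage points)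



- which of the two there is more of at the end, Sunday's (other capture product / target)
- which of the two there is more of at the end, Friday's (other capture product / target)
- which of the two there is more of at the end, Wednesday's (other capture product / target)
- final target, as a percentage of the substrate charged, in Sunday's
- final target, as a percentage of the substrate charged, in Friday's
- final target, as a percentage of the substrate charged, in Wednesday's

The runs allow this picture: substrate left at 50.0 h reads 24.9%, 20.0% and 16.9% while second nucleophile rises from 1.1 equiv to 7.2 equiv. We take first readings and count consumed substrate that is not target as other capture product. The east run then gives 2.53 and the north-east run 2.46. The north-west reading comes later, at 10.0 h against 4.00 h, and gives 1.51, so we set it aside. Our S, the selectivity factor, target formed per other capture product at equal equivalents of the two nucleophiles, is 2.50.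

Next comes consumption. Extending first-order decay from the nearest run to 2.0 d gives 73.7% consumed in Sunday's, 78.7% in Friday's and 81.9% in Wednesday's. The split then puts Sunday's target at 46.0%, ahead of other capture product at 27.7%.

That link is weak: it counts target as kept. Yet north-west target reads 24.3%, then 24.0%, while substrate falls from 31.6% to 24.9%. We reforge it with a retention ρ, the last target reading over what the split allows: 0.496 north-west, 0.538 east, 0.527 north-east, mean 0.520. We commit to target 23.9% in Sunday's, 16.3% in Friday's and 8.95% in Wednesday's. In our reckoning Sunday's order flips, with target now 3.8 percentage points behind other capture product, and other capture product leads in Friday's at 47.2% and in Wednesday's at 64.6%.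

The forecast, on its own grounds, that “the first nucleophile is being used up, probably by the protic impurity”, puts other capture product ahead in Sunday's, other capture product in Friday's and other capture product in Wednesday's, with target 23.7%, 17.6% and 9.3%.

The flasks give target 24.4%, 16.6% and 9.04%, against other capture product 29.8%, 48.9% and 65.8%.

    first nucleophile + intermediate → target (k = 92.0 M⁻¹ h⁻¹)
    target ⇌ isomer of the product (K = 0.470, k = 0.0240 h⁻¹)
    substrate ⇌ intermediate (K = 0.0130, k = 0.0400 h⁻¹)
    target → over-reaction product (k = 0.0120 h⁻¹)
    second nucleophile + protic impurity → quenched reagent (k = 0.200 M⁻¹ h⁻¹)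
    second nucleophile + intermediate → other capture product (k = 38.0 M⁻¹ h⁻¹)

Friday's has, from its charges, S·b/d of 0.665; target, isomer of the product and over-reaction product together over other capture product end there at 0.624. The neighbour is Friday's with 3.20 equiv of first nucleophile, so S·b/d becomes 2.66, and the same end ratio stands at 2.68. With ρ and the 82.9% of substrate consumed there, the reckoning puts target at 31.3%. The neighbour ends with target 32.6% against other capture product 22.6%.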